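**The pile.** A catalyst works like a bricklayer with a pile: at a loading of 0.2 mol%, each catalyst molecule has on average 500 turnovers to make before the substrate is gone. The flasks and earlier runs are these:

| flask | substrate | coupling partner | protic impurity | precatalyst | temperature | remark | time |
|---|---|---|---|---|---|---|---|
| south-east | 0.072 M | 0.77 equiv | 1.44 mM | 0.2 mol% | 95 °C | run made earlier |  |
| north-east | 0.072 M | 6.2 equiv | 1.44 mM | 0.2 mol% | 106 °C | run made earlier |  |
| green | 0.072 M | 8.00 equiv | 1.44 mM | 0.2 mol% | 100 °C |  | 40 h |
| ochre | 0.072 M | 6.00 equiv | 1.44 mM | 0.2 mol% | 100 °C |  | 40 h |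
| violet | 0.072 M | 1.30 equiv | 1.44 mM | 0.2 mol% | 100 °C |  | 40 h |
| blue | 0.072 M | 4.00 equiv | 1.44 mM | 0.2 mol% | 100 °C |  | 40 h |
| amber | 0.072 M | 2.00 equiv | 1.44 mM | 0.2 mol% | 100 °C |  | 40 h |

| run | time / h | target / % | substrate / % |
|---|---|---|---|
| south-east | 1.00 | 0 | 100.1 |
| south-east | 3.00 | 0 | 100.0 |
| south-east | 6.00 | 0.1 | 99.9 |
| south-east | 8.00 | 0.3 | 100.4 |
| south-east | 12.0 | 0 | 99.5 |
| south-east | 15.0 | 0.5 | 99.1 |
| south-east | 20.0 | 0.9 | 99.8 |
| north-east | 1.50 | 0 | 99.8 |
| north-east | 2.50 | 0.5 | 99.6 |
| north-east | 4.00 | 1.6 | 98.8 |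
| north-east | 6.00 | 3.6 | 95.7 |
| north-east | 8.00 | 6.0 | 93.4 |
| north-east | 12.0 | 12.1 | 88.6 |
| north-east | 20.0 | 24.4 | 76.5 |

(scatter of a reading: 0.5 percentage points)

- ranking by amount of target, in percent of the substrate charged, from high to low, at 40 h (green / ochre / violet / blue / amber)
- the amount of target, in percent of the substrate charged of the flask you put first, at 40 h
- the amount of target, in percent of the substrate charged of the flask you put last, at 40 h

**The waking.** The north-east run reads 0 % target at 1.50 h. I take the catalyst then to be waiting as precatalyst, which the coupling partner wakes slowly.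

**The round.** Between 12.0 h and 20.0 h, north-east target climbs from 12.1 % to 24.4 % while substrate falls. This slope over the loading reads 7.69 h⁻¹: the turnover pace, turnovers per charged catalyst per hour, the usual turnover frequency. Traced back, the line gives a lag of 4.13 h, far longer than one turn of 0.130 h, so I read the waking as the slow stage of the north-east run and the round as quick.

**The count.** For the cooler bath at 100 °C I guess a factor of 0.7, which gives a pace of 5.38 h⁻¹ and a lag of 5.90 h. Ochre, closest to north-east in partner, then counts 183 turnovers by 40 h, or 36.7 % of its pile, so I expect substrate to remain. Green holds more partner than the others, so I put it first and above ochre's count, and I rank the rest by partner.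

**The slow end.** I expect violet to be still waking at 40 h, with active catalyst growing about steadily and target growing about with time squared. Scaling the south-east reading of 0.9 % by time squared, by partner once and by my bath factor gives violet 8.68 %, a figure as loose as that small reading. Violet's 1.30 equiv of partner covers its substrate, and the protic impurity can take 1.54 % of that partner.

**The result.** The forecast ranks green > ochre > blue > amber > violet, with 38 % first and 7 % last, holding that “the rate is roughly zero order in substrate”; my order is the same, and my violet is higher than its figure. The simulation gives green > ochre > blue > amber > violet, with green at 35.2 %, ochre at 31.0 % and violet at 7.55 %.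

    catalyst intermediate C → free catalyst + target (k = 9.62 h⁻¹, Ea = 115 kJ mol⁻¹)
    coupling partner + protic impurity → quenched reagent (k = 11.2 M⁻¹ h⁻¹, Ea = 67.0 kJ mol⁻¹)
    coupling partner + precatalyst → free catalyst + spent reagent (k = 0.245 M⁻¹ h⁻¹, Ea = 88.0 kJ mol⁻¹)
    coupling partner + catalyst intermediate B → catalyst intermediate C (k = 477 M⁻¹ h⁻¹, Ea = 77.0 kJ mol⁻¹)
    catalyst intermediate A ⇌ catalyst intermediate B (K = 0.125, k = 131 h⁻¹, Ea = 111 kJ mol⁻¹, ΔH = −5.00 kJ mol⁻¹)
    substrate + free catalyst → catalyst intermediate A (k = 414 M⁻¹ h⁻¹, Ea = 58.0 kJ mol⁻¹)
    (constants at 100 °C)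

**Green again.** Green's 35.2 % is 176 turnovers, which at my pace, reckoned from north-east for the 100 °C bath, takes 32.7 h of its 40 h. The neighbour is green read at 4.0 d. My pace adds 301 turnovers in the extra 56.0 h, which would bring the count to 95.5 % of the pile. That flask holds 82.0 % target, or 410 turnovers, with 17.9 % of the substrate left.

The numbers in the tables are simulated from invented constants; scatter was added.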